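**Strategy.** Ring C is a resorcinol whose C1′ carries chromone C2 and whose C6′ carries the methylene to pyranone C6, with oxygen at C2′ and C4′: the oxygenation pattern of a folded 2,4,6-triketone. The route therefore rests on cutting C1′–C6′. One base-mediated aldol condensation joins the chromone-bound methylene to the C6′ ketone, and loss of water with enolization delivers the aromatic ring with both phenols in a single operation. Its precursor is a linear seven-carbon 2,4,6-trioxo chain held between a 7-methoxy-5-methylchromone and a 4-hydroxy-2-pyranone, assembled by two Claisen acylations of a ketal-protected 3-oxoglutarate diester.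

Key step: step 7

Assumption: rotation about the C2–C1′ bond is taken to be fast at room temperature, so 11 and 12 have no stereochemical element to set; 10 is drawn as its all-keto tautomer.

Chain numbering used below: C1′ (CH2 on chromone C2), C2′, C4′, C6′ (carbonyl carbons), C3′, C5′ (CH2 between them), C7 (CH2 on pyranone C6).

**Step 1**
Reactants: 1 1-(2,4-dihydroxy-6-methylphenyl)ethanone
Product: 2 1-(2-hydroxy-4-methoxy-6-methylphenyl)ethanone
Conditions: MeI (1.1 equiv), K2CO3 (1.2 equiv), acetone, reflux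
Reagents that add atoms: iodomethane, CI
Why: Williamson etherification should be selective for the 4-hydroxyl, because the 2-hydroxyl is held in a hydrogen bond to the acetyl carbonyl and is the weaker nucleophile.

**Step 2**
Reactants: 2 1-(2-hydroxy-4-methoxy-6-methylphenyl)ethanone
Product: 4 7-methoxy-2,5-dimethyl-4H-chromen-4-one, via 1-(2-hydroxy-4-methoxy-6-methylphenyl)butane-1,3-dione 3 (not isolated)
Conditions: NaH (3.5 equiv), EtOAc, THF, reflux; then AcOH, conc. HCl (cat.), 90 °C
Reagents that add atoms: ethyl acetate, CCOC(C)=O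
Why: A Claisen condensation of the ketone enolate with ethyl acetate gives the β-diketone 3, and acid-catalysed cyclodehydration (phenol oxygen onto the terminal carbonyl, loss of water) closes the 2-methylchromone, the standard entry to this ring system.

**Step 3**
Reactants: 5 dimethyl 3-oxopentanedioate
Product: 6 dimethyl 2,2'-(1,3-dioxolane-2,2-diyl)diacetate
Conditions: HOCH2CH2OH (1.5 equiv), p-TsOH·H2O (cat.), toluene, reflux, Dean–Stark
Reagents that add atoms: ethane-1,2-diol, OCCO
Why: Acid-catalysed ketalization with azeotropic removal of water masks the ketone of the symmetrical β-keto diester as its 1,3-dioxolane, which removes the acidic central positions and insulates the two ester groups.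

**Step 4**
Reactants: 4 7-methoxy-2,5-dimethyl-4H-chromen-4-one; 6 dimethyl 2,2'-(1,3-dioxolane-2,2-diyl)diacetate
Product: 7 methyl 2-{2-[3-(7-methoxy-5-methyl-4-oxo-4H-chromen-2-yl)-2-oxopropyl]-1,3-dioxolan-2-yl}acetate
Conditions: 4, LiN(SiMe3)2 (2.2 equiv), THF, –78 °C; cannulated into 6 (3 equiv), THF, –78 to –40 °C; AcOH
Reagents that add atoms: none
Why: The 2-methyl group is the vinylogous α-position of the chromone carbonyl, so lateral lithiation followed by Claisen acylation on one ester group of 6 (in excess against double acylation) should give the ketone, which the second equivalent of base holds as its enolate until the cold quench.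

**Step 5**
Reactants: 7 methyl 2-{2-[3-(7-methoxy-5-methyl-4-oxo-4H-chromen-2-yl)-2-oxopropyl]-1,3-dioxolan-2-yl}acetate; 8 4-hydroxy-6-methyl-2H-pyran-2-one
Product: 9 2-(3-{2-[3-(4-hydroxy-2-oxo-2H-pyran-6-yl)-2-oxopropyl]-1,3-dioxolan-2-yl}-2-oxopropyl)-7-methoxy-5-methyl-4H-chromen-4-one
Conditions: 8 (3.5 equiv), LiN(iPr)2 (7 equiv), THF, –78 to 0 °C; then 7, –78 to 0 °C; AcOH
Reagents that add atoms: none
Why: Two equivalents of base turn 8 into its O,C-dianion, whose 6-methylene carbanion undergoes a Claisen acylation with the ester of 7; 7 reacts as its C1′ enolate, which shields the chromone and the C2′ ketone, while the ketal keeps the ester unconjugated and electrophilic.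

**Step 6**
Reactants: 9 2-(3-{2-[3-(4-hydroxy-2-oxo-2H-pyran-6-yl)-2-oxopropyl]-1,3-dioxolan-2-yl}-2-oxopropyl)-7-methoxy-5-methyl-4H-chromen-4-one
Product: 10 2-[7-(4-hydroxy-2-oxo-2H-pyran-6-yl)-2,4,6-trioxoheptyl]-7-methoxy-5-methyl-4H-chromen-4-one
Conditions: 2 M aq. HCl, THF, rt (to 40 °C if slow); extracted and used at once
Reagents that add atoms: water, O
Why: Acid-catalysed hydrolysis of the 1,3-dioxolane should release the C4′ ketone under conditions too mild for cyclodehydration of the triketone.

**Step 7**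
Reactants: 10 2-[7-(4-hydroxy-2-oxo-2H-pyran-6-yl)-2,4,6-trioxoheptyl]-7-methoxy-5-methyl-4H-chromen-4-one
Product: 11 2-{2,4-dihydroxy-6-[(4-hydroxy-2-oxo-2H-pyran-6-yl)methyl]phenyl}-7-methoxy-5-methyl-4H-chromen-4-one
Conditions: K2CO3 (3 equiv), MeOH/H2O 4:1, 0 °C to rt, argon; 1 M HCl work-up (pH 2)
Reagents that add atoms: none
Why: Carbonate converts 10 into its pyranone 4-oxide and enolates; the C1′ methylene, acidified by the C2′ ketone and vinylogously by the chromone C4 carbonyl through C2=C3, adds as its enolate to the C6′ ketone, and the adduct should lose water (E1cB) and tautomerize at C2′ and C4′ to the resorcinol. This is the intramolecular aldol condensation–aromatization of a β-triketone, the polyketide-type route to resorcinols. Ring C closes in a 6-(enolendo)-exo-trig mode. No stereocenter is created. The step needs regioselectivity for C1′-to-C6′ closure over C7-to-C2′ closure and over bonding through chromone C3; the substrate should secure it because C7 sits on an anionic, electron-rich pyranone oxide and is the weaker carbon acid, the 7-O-methyl group keeps the chromone neutral and electron-withdrawing, and attack through C3 would break the conjugation of the chromone's pyranone ring.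

**Step 8**
Reactants: 11 2-{2,4-dihydroxy-6-[(4-hydroxy-2-oxo-2H-pyran-6-yl)methyl]phenyl}-7-methoxy-5-methyl-4H-chromen-4-one
Product: 12 2-{2,4-dihydroxy-6-[(4-hydroxy-2-oxo-2H-pyran-6-yl)methyl]phenyl}-7-hydroxy-5-methyl-4H-chromen-4-one
Conditions: BBr3 (8 equiv), CH2Cl2, –78 °C to rt; then H2O, 0 °C
Reagents that add atoms: none
Why: Lewis acid-mediated aryl methyl ether cleavage by BBr3 is the only alkyl–oxygen scission available, since every other C–O bond in 11 ends at an sp2 carbon, and the borates of the phenols and the pyranone hydroxyl are hydrolysed on work-up.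

**Compound list**
1 | 1-(2,4-dihydroxy-6-methylphenyl)ethanone | CC(=O)c1c(C)cc(O)cc1O | starting material
2 | 1-(2-hydroxy-4-methoxy-6-methylphenyl)ethanone | CC(=O)c1c(C)cc(OC)cc1O | intermediate
3 | 1-(2-hydroxy-4-methoxy-6-methylphenyl)butane-1,3-dione | CC(=O)CC(=O)c1c(C)cc(OC)cc1O | intermediate (not isolated)
4 | 7-methoxy-2,5-dimethyl-4H-chromen-4-one | Cc1cc(OC)cc2oc(C)cc(=O)c12 | intermediate
5 | dimethyl 3-oxopentanedioate | COC(=O)CC(=O)CC(=O)OC | starting material
6 | dimethyl 2,2'-(1,3-dioxolane-2,2-diyl)diacetate | COC(=O)CC1(CC(=O)OC)OCCO1 | intermediate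
7 | methyl 2-{2-[3-(7-methoxy-5-methyl-4-oxo-4H-chromen-2-yl)-2-oxopropyl]-1,3-dioxolan-2-yl}acetate | Cc1cc(OC)cc2oc(CC(=O)CC3(CC(=O)OC)OCCO3)cc(=O)c12 | intermediate
8 | 4-hydroxy-6-methyl-2H-pyran-2-one | Cc1cc(O)cc(=O)o1 | starting material
9 | 2-(3-{2-[3-(4-hydroxy-2-oxo-2H-pyran-6-yl)-2-oxopropyl]-1,3-dioxolan-2-yl}-2-oxopropyl)-7-methoxy-5-methyl-4H-chromen-4-one | Cc1cc(OC)cc2oc(CC(=O)CC3(CC(=O)Cc4cc(O)cc(=O)o4)OCCO3)cc(=O)c12 | intermediate
10 | 2-[7-(4-hydroxy-2-oxo-2H-pyran-6-yl)-2,4,6-trioxoheptyl]-7-methoxy-5-methyl-4H-chromen-4-one | Cc1cc(OC)cc2oc(CC(=O)CC(=O)CC(=O)Cc3cc(O)cc(=O)o3)cc(=O)c12 | intermediate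
11 | 2-{2,4-dihydroxy-6-[(4-hydroxy-2-oxo-2H-pyran-6-yl)methyl]phenyl}-7-methoxy-5-methyl-4H-chromen-4-one | Cc1cc(OC)cc2oc(-c3c(O)cc(O)cc3Cc3cc(O)cc(=O)o3)cc(=O)c12 | intermediate
12 | 2-{2,4-dihydroxy-6-[(4-hydroxy-2-oxo-2H-pyran-6-yl)methyl]phenyl}-7-hydroxy-5-methyl-4H-chromen-4-one | Cc1cc(O)cc2oc(-c3c(O)cc(O)cc3Cc3cc(O)cc(=O)o3)cc(=O)c12 | target

Total step count: 8
Longest linear sequence: 7 steps (steps 1, 2, 4, 5, 6, 7, 8; step 3 is a side branch)

**Steps most likely to fail**

Step 7. What may go wrong: closure through the other methylene (C7 onto the C2′ ketone) or through chromone C3, or base-induced retro-Claisen fragmentation of the triketone, in competition with the C1′-to-C6′ aldol. Fallback, setting out from 2 and returning at 12: ring C is brought in as a finished arene and the chromone is built on it as a 2-arylchromone, so that no regiochemical choice remains. Vilsmeier–Haack formylation (POCl3, DMF) of commercial methyl (3,5-dimethoxyphenyl)acetate should give methyl 2-(2-formyl-3,5-dimethoxyphenyl)acetate F1. Claisen–Schmidt condensation of F1 with 2 (NaOMe, MeOH, which keeps the methyl ester) should give methyl 2-{2-[(E)-3-(2-hydroxy-4-methoxy-6-methylphenyl)-3-oxoprop-1-en-1-yl]-3,5-dimethoxyphenyl}acetate F2. Oxidative cyclization of this 2′-hydroxychalcone (I2 cat., DMSO, 120 °C) should give methyl 2-[3,5-dimethoxy-2-(7-methoxy-5-methyl-4-oxo-4H-chromen-2-yl)phenyl]acetate F3. Claisen acylation of the dianion of methyl acetoacetate (NaH, then n-BuLi, THF, in excess) by the ester of F3 should give methyl 6-[3,5-dimethoxy-2-(7-methoxy-5-methyl-4-oxo-4H-chromen-2-yl)phenyl]-3,5-dioxohexanoate F4. Lactonization (DBU, toluene, reflux) should give 2-{2,4-dimethoxy-6-[(4-hydroxy-2-oxo-2H-pyran-6-yl)methyl]phenyl}-7-methoxy-5-methyl-4H-chromen-4-one F5. BBr3 in CH2Cl2 would then cleave the three aryl methyl ethers and give 12.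

Step 5. What may go wrong: proton transfer from 7 to the pyranone dianion faster than C-acylation, followed on warming by β-elimination of a ketal oxygen or Dieckmann-type self-acylation of the enolate of 7. Fallback, setting out from 8 (with 6) and returning at 9: the order of the two Claisen acylations is inverted. The dianion of 8 (LiN(iPr)2, 2 equiv, THF) is acylated with an excess of the diester 6, which carries no acidic ketone, to give methyl 2-{2-[3-(4-hydroxy-2-oxo-2H-pyran-6-yl)-2-oxopropyl]-1,3-dioxolan-2-yl}acetate F6. F6 is converted into its dianion with LiN(SiMe3)2 (2 equiv), and its remaining ester is acylated by the lateral lithium anion of chromone 4 (used in excess, surplus 4 recovered). The last carbon–carbon bond is then made by the less basic of the two carbanions, and an acetic acid quench gives 9.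

Step 6. What may go wrong: slow cleavage of a dioxolane flanked by two acylmethyl groups, so that the forcing needed triggers acid-catalysed O-cyclization of the liberated triketone to a 4-pyranone or an uncontrolled aldol closure. Fallback, setting out from 9 and returning at 12: the hydrolysis is omitted and 9 itself is treated with K2CO3 in MeOH (rt to 50 °C). The same C1′-to-C6′ aldol condensation should occur, and the ring should aromatize by β-elimination of one ketal oxygen from C4′. This gives 2-{2-hydroxy-4-(2-hydroxyethoxy)-6-[(4-hydroxy-2-oxo-2H-pyran-6-yl)methyl]phenyl}-7-methoxy-5-methyl-4H-chromen-4-one F7. BBr3 in CH2Cl2 then cleaves both the 7-O-methyl and the 4′-O-(2-hydroxyethyl) aryl ether and gives 12.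

**Further compounds**
F1 | step 7 | methyl 2-(2-formyl-3,5-dimethoxyphenyl)acetate | COC(=O)Cc1cc(OC)cc(OC)c1C=O
F2 | step 7 | methyl 2-{2-[(E)-3-(2-hydroxy-4-methoxy-6-methylphenyl)-3-oxoprop-1-en-1-yl]-3,5-dimethoxyphenyl}acetate | COC(=O)Cc1cc(OC)cc(OC)c1/C=C/C(=O)c1c(C)cc(OC)cc1O
F3 | step 7 | methyl 2-[3,5-dimethoxy-2-(7-methoxy-5-methyl-4-oxo-4H-chromen-2-yl)phenyl]acetate | COC(=O)Cc1cc(OC)cc(OC)c1-c1cc(=O)c2c(C)cc(OC)cc2o1
F4 | step 7 | methyl 6-[3,5-dimethoxy-2-(7-methoxy-5-methyl-4-oxo-4H-chromen-2-yl)phenyl]-3,5-dioxohexanoate | COC(=O)CC(=O)CC(=O)Cc1cc(OC)cc(OC)c1-c1cc(=O)c2c(C)cc(OC)cc2o1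
F5 | step 7 | 2-{2,4-dimethoxy-6-[(4-hydroxy-2-oxo-2H-pyran-6-yl)methyl]phenyl}-7-methoxy-5-methyl-4H-chromen-4-one | Cc1cc(OC)cc2oc(-c3c(OC)cc(OC)cc3Cc3cc(O)cc(=O)o3)cc(=O)c12
F6 | step 5 | methyl 2-{2-[3-(4-hydroxy-2-oxo-2H-pyran-6-yl)-2-oxopropyl]-1,3-dioxolan-2-yl}acetate | COC(=O)CC1(CC(=O)Cc2cc(O)cc(=O)o2)OCCO1
F7 | step 6 | 2-{2-hydroxy-4-(2-hydroxyethoxy)-6-[(4-hydroxy-2-oxo-2H-pyran-6-yl)methyl]phenyl}-7-methoxy-5-methyl-4H-chromen-4-one | Cc1cc(OC)cc2oc(-c3c(O)cc(OCCO)cc3Cc3cc(O)cc(=O)o3)cc(=O)c12
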